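**Retrosynthetic overview**
1. Target 22 ⇒ (desilylation) 21 ⇒ enol-ether C(sp2)–O disconnection into (S)-alcohol 12 and (Z)-vinyl iodide 20; the coupling touches neither the carbinol C–O bond nor the alkene geometry.
2. 12 ⇒ ketone 11 (CBS reduction sets S) ⇒ aldehyde 9 ⇒ chromene 7 ⇒ chromanone 4.
3. Key C–C bond: C2–C3 of the pyran ring, made by intermolecular aldol condensation of 2',4'-dihydroxyacetophenone 1 with acetone 2 (Kabbe reaction), with oxa-Michael ring closure in the same pot.
4. 20 ⇒ propargyl alcohol 15 + the aryl Grignard reagent from 2-bromo-5-methylphenol 13 (hydroxyl-directed anti-carbomagnesiation; iodine quench fixes Z).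
5. Ring order: only the pyran ring is built (step 1; its 3,4-double bond in step 4); both benzene rings are bought.

Assumption: the SMILES is read as S at the benzylic ether carbon and Z at the enol ether (ether oxygen cis to CH2OH, trans to the aryl ring).

**Step 1**
Reactants: 1 2',4'-dihydroxyacetophenone; 2 acetone
Product: 4 7-hydroxy-2,2-dimethylchroman-4-one, via aldol-condensation enone 3 (not isolated)
Conditions: pyrrolidine (1.5 equiv), acetone (5 equiv), toluene, reflux (Dean–Stark), 8 h; 1 M HCl wash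
Reagents that add atoms: none
Why: Kabbe chromanone synthesis, in which the pyrrolidine-mediated intermolecular aldol condensation of the acetophenone methyl group with acetone forms the C3–C2 bond and the ortho phenol then closes the ring by intramolecular oxa-Michael addition (no stereocenter).

**Step 2**
Reactants: 4 7-hydroxy-2,2-dimethylchroman-4-one
Product: 5 7-methoxy-2,2-dimethylchroman-4-one
Conditions: MeI, K2CO3, acetone, reflux
Reagents that add atoms: iodomethane, CI
Why: Williamson etherification of the only phenol, which is para to the carbonyl and not chelated.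

**Step 3**
Reactants: 5 7-methoxy-2,2-dimethylchroman-4-one
Product: 6 (±)-7-methoxy-2,2-dimethylchroman-4-ol
Conditions: NaBH4, MeOH, 0 °C to rt
Reagents that add atoms: none
Why: Borohydride reduction of the aryl ketone; the racemic carbinol centre is removed in the next step.

**Step 4**
Reactants: 6 (±)-7-methoxy-2,2-dimethylchroman-4-ol
Product: 7 7-methoxy-2,2-dimethyl-2H-chromene
Conditions: TsOH·H2O (5 mol%), toluene, 80 °C, 45 min
Reagents that add atoms: none
Why: Acid-catalysed E1 dehydration through the alkoxy-stabilised benzylic cation gives the conjugated chromene, with a short reaction time to avoid acid dimerisation.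

**Step 5**
Reactants: 7 7-methoxy-2,2-dimethyl-2H-chromene
Product: 9 7-methoxy-2,2-dimethyl-2H-chromene-6-carbaldehyde, via aryl iminium chloride 8 (not isolated)
Conditions: POCl3 (1.3 equiv), DMF, 0 °C to 50 °C; then ice, aq NaOH to pH 8
Reagents that add atoms: N,N-dimethylformamide, CN(C)C=O (formyl carbon); water, O (carbonyl oxygen)
Why: Vilsmeier–Haack formylation, an electrophilic aromatic substitution directed to C6 (para to the ring oxygen, ortho to OMe), while C8 is hindered between two oxygens.

**Step 6**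
Reactants: 9 7-methoxy-2,2-dimethyl-2H-chromene-6-carbaldehyde
Product: 10 (±)-1-(7-methoxy-2,2-dimethyl-2H-chromen-6-yl)ethan-1-ol
Conditions: MeMgBr, THF, 0 °C; aq NH4Cl/NH3 (pH 8)
Reagents that add atoms: methylmagnesium bromide, C[Mg]Br
Why: Grignard addition to the aldehyde, with a non-acidic work-up because this benzylic alcohol ionises easily.

**Step 7**
Reactants: 10 (±)-1-(7-methoxy-2,2-dimethyl-2H-chromen-6-yl)ethan-1-ol
Product: 11 1-(7-methoxy-2,2-dimethyl-2H-chromen-6-yl)ethan-1-one (encecalin)
Conditions: MnO2 (10 equiv), CH2Cl2, rt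
Reagents that add atoms: none
Why: Neutral MnO2 oxidation of an activated benzylic alcohol, which leaves the chromene double bond untouched.

**Step 8**
Reactants: 11 encecalin
Product: 12 (1S)-1-(7-methoxy-2,2-dimethyl-2H-chromen-6-yl)ethan-1-ol
Conditions: (R)-2-methyl-CBS-oxazaborolidine (20 mol%), catecholborane (1.5 equiv), toluene, −78 to −40 °C; then MeOH, 1 M NaOH wash; use at once
Reagents that add atoms: none
Why: Corey–Bakshi–Shibata reduction, in which the (R)-oxazaborolidine binds the ketone with the aryl group as the large substituent and delivers hydride to the Re face to give the S alcohol, and catecholborane does not hydroborate the chromene alkene.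

**Step 9**
Reactants: 13 2-bromo-5-methylphenol
Product: 14 1-bromo-2-(methoxymethoxy)-4-methylbenzene
Conditions: MOMCl, i-Pr2NEt, CH2Cl2, 0 °C to rt
Reagents that add atoms: chloromethyl methyl ether, COCCl
Why: O-alkylation of the phenol to a MOM acetal that tolerates the Grignard chemistry of the next step.

**Step 10**
Reactants: 14 1-bromo-2-(methoxymethoxy)-4-methylbenzene (2.5 equiv); 15 prop-2-yn-1-ol
Product: 18 (Z)-3-iodo-2-[2-(methoxymethoxy)-4-methylphenyl]prop-2-en-1-ol, via aryl Grignard reagent 16 (not isolated), via cyclic alkenylmagnesium alkoxide 17 (not isolated)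
Conditions: Mg, THF, reflux; then 15 (0.4 equiv), CuI (10 mol% on 15), THF, 0 °C to reflux, 16 h; then I2, THF, −40 to 0 °C; aq Na2S2O3
Reagents that add atoms: iodine, [I][I]
Why: CuI-catalysed hydroxyl-directed anti-carbomagnesiation of the propargylic alkoxide (Duboudin reaction) puts the aryl group on C2 and magnesium on C3 cis to CH2O in a five-membered chelate, and iodinolysis with retention gives the Z iodide (iodine cis to CH2OH).

**Step 11**
Reactants: 18 (Z)-3-iodo-2-[2-(methoxymethoxy)-4-methylphenyl]prop-2-en-1-ol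
Product: 19 2-[(Z)-3-hydroxy-1-iodoprop-1-en-2-yl]-5-methylphenol
Conditions: conc. HCl (cat.), MeOH, 40 °C
Reagents that add atoms: none
Why: Acid transacetalisation removes the MOM group while the molecule is still acid-stable, so that a fluoride-labile group can carry the phenol to the end.

**Step 12**
Reactants: 19 2-[(Z)-3-hydroxy-1-iodoprop-1-en-2-yl]-5-methylphenol
Product: 20 {[(Z)-3-iodo-2-(4-methyl-2-{[tri(propan-2-yl)silyl]oxy}phenyl)prop-2-en-1-yl]oxy}tri(propan-2-yl)silane
Conditions: TIPSOTf (2.4 equiv), 2,6-lutidine, CH2Cl2, 0 °C to rt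
Reagents that add atoms: triisopropylsilyl trifluoromethanesulfonate, CC(C)[Si](OS(=O)(=O)C(F)(F)F)(C(C)C)C(C)C
Why: Exhaustive silylation masks both hydroxyl groups as bulky TIPS ethers that resist Cs2CO3 and alkoxide at 80 °C and leave under neutral-to-basic fluoride conditions.

**Step 13**
Reactants: 12 (1S)-1-(7-methoxy-2,2-dimethyl-2H-chromen-6-yl)ethan-1-ol; 20 bis-TIPS (Z)-vinyl iodide (1.3 equiv)
Product: 21 6-[(1S)-1-{[(1Z)-2-(4-methyl-2-{[tri(propan-2-yl)silyl]oxy}phenyl)-3-{[tri(propan-2-yl)silyl]oxy}prop-1-en-1-yl]oxy}ethyl]-7-methoxy-2,2-dimethyl-2H-chromene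
Conditions: CuI (20 mol%), 3,4,7,8-tetramethyl-1,10-phenanthroline (40 mol%), Cs2CO3 (2 equiv), toluene, 4 Å MS, 80 °C, Ar
Reagents that add atoms: none
Why: Ullmann-type CuI-catalysed C(sp2)–O coupling of an alcohol with a vinyl iodide proceeds with retention of alkene geometry, and because the carbinol C–O bond is never broken the S centre is carried through under purely basic conditions.

**Step 14**
Reactants: 21 bis-TIPS ether
Product: 22 2-[(1Z)-3-hydroxy-1-{(1S)-1-(7-methoxy-2,2-dimethyl-2H-chromen-6-yl)ethoxy}prop-1-en-2-yl]-5-methylphenol (target)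
Conditions: Bu4NF (3 equiv), THF, 0 °C to rt; aq NaHCO3; Et3N-treated silica
Reagents that add atoms: none
Why: Fluoride-mediated desilylation frees the phenol and the primary alcohol without any acid, so the acid-labile benzylic enol ether and its S centre survive.

**Compound list**
1 | 1-(2,4-dihydroxyphenyl)ethan-1-one (2',4'-dihydroxyacetophenone) | CC(=O)c1ccc(O)cc1O | starting material
2 | acetone | CC(C)=O | starting material
3 | 1-(2,4-dihydroxyphenyl)-3-methylbut-2-en-1-one | CC(C)=CC(=O)c1ccc(O)cc1O | intermediate (not isolated)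
4 | 7-hydroxy-2,2-dimethylchroman-4-one | CC1(C)CC(=O)c2ccc(O)cc2O1 | intermediate
5 | 7-methoxy-2,2-dimethylchroman-4-one | CC1(C)CC(=O)c2ccc(OC)cc2O1 | intermediate
6 | (±)-7-methoxy-2,2-dimethylchroman-4-ol | CC1(C)CC(O)c2ccc(OC)cc2O1 | intermediate
7 | 7-methoxy-2,2-dimethyl-2H-chromene | CC1(C)C=Cc2ccc(OC)cc2O1 | intermediate
8 | N-[(7-methoxy-2,2-dimethyl-2H-chromen-6-yl)methylidene]-N-methylmethanaminium chloride | COc1cc2OC(C)(C)C=Cc2cc1C=[N+](C)C.[Cl-] | intermediate (not isolated)
9 | 7-methoxy-2,2-dimethyl-2H-chromene-6-carbaldehyde | COc1cc2OC(C)(C)C=Cc2cc1C=O | intermediate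
10 | (±)-1-(7-methoxy-2,2-dimethyl-2H-chromen-6-yl)ethan-1-ol | COc1cc2OC(C)(C)C=Cc2cc1C(C)O | intermediate
11 | 1-(7-methoxy-2,2-dimethyl-2H-chromen-6-yl)ethan-1-one (encecalin) | COc1cc2OC(C)(C)C=Cc2cc1C(C)=O | intermediate
12 | (1S)-1-(7-methoxy-2,2-dimethyl-2H-chromen-6-yl)ethan-1-ol | COc1cc2c(cc1[C@H](C)O)C=CC(C)(C)O2 | intermediate
13 | 2-bromo-5-methylphenol | Cc1ccc(Br)c(O)c1 | starting material
14 | 1-bromo-2-(methoxymethoxy)-4-methylbenzene | COCOc1cc(C)ccc1Br | intermediate
15 | prop-2-yn-1-ol (propargyl alcohol) | C#CCO | starting material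
16 | [2-(methoxymethoxy)-4-methylphenyl]magnesium bromide | COCOc1cc(C)ccc1[Mg]Br | intermediate (not isolated)
17 | 4-[2-(methoxymethoxy)-4-methylphenyl]-2,5-dihydro-1,2-oxamagnesole (Mg on the vinyl CH and on the CH2O oxygen) | COCOc1cc(C)ccc1C1=C[Mg]OC1 | intermediate (not isolated)
18 | (Z)-3-iodo-2-[2-(methoxymethoxy)-4-methylphenyl]prop-2-en-1-ol (iodine cis to CH2OH) | I/C=C(\CO)c1ccc(C)cc1OCOC | intermediate
19 | 2-[(Z)-3-hydroxy-1-iodoprop-1-en-2-yl]-5-methylphenol | I/C=C(\CO)c1ccc(C)cc1O | intermediate
20 | {[(Z)-3-iodo-2-(4-methyl-2-{[tri(propan-2-yl)silyl]oxy}phenyl)prop-2-en-1-yl]oxy}tri(propan-2-yl)silane | I/C=C(\CO[Si](C(C)C)(C(C)C)C(C)C)c1ccc(C)cc1O[Si](C(C)C)(C(C)C)C(C)C | intermediate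
21 | 6-[(1S)-1-{[(1Z)-2-(4-methyl-2-{[tri(propan-2-yl)silyl]oxy}phenyl)-3-{[tri(propan-2-yl)silyl]oxy}prop-1-en-1-yl]oxy}ethyl]-7-methoxy-2,2-dimethyl-2H-chromene | COc1cc2c(cc1[C@H](C)O/C=C(\CO[Si](C(C)C)(C(C)C)C(C)C)c1ccc(C)cc1O[Si](C(C)C)(C(C)C)C(C)C)C=CC(C)(C)O2 | intermediate
22 | 2-[(1Z)-3-hydroxy-1-{(1S)-1-(7-methoxy-2,2-dimethyl-2H-chromen-6-yl)ethoxy}prop-1-en-2-yl]-5-methylphenol | COc1cc2c(cc1[C@H](C)O/C=C(\CO)c1ccc(C)cc1O)C=CC(C)(C)O2 | target

**Totals**
Total step count: 14. Longest linear sequence: 10 steps (steps 1–8, 13, 14); the vinyl iodide branch is steps 9–12.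

**Three steps most likely to fail**

Step 13 (C–O coupling). The secondary benzylic alkoxide is hindered and can be oxidised to 11 by copper alkoxide β-hydride loss, and silyl transfer from the aryl TIPS ether is possible. The fallback replaces the Ullmann coupling with an oxidative Chan–Lam–Evans etherification. It sets out from 20: Miyaura borylation (B2pin2, PdCl2(dppf), KOPh, toluene, 50 °C, retention of geometry) gives the (Z)-alkenyl pinacol boronate F1. F1 (2–3 equiv) is then coupled with 12 using Cu(OAc)2 (2 equiv), Et3N, 4 Å MS, CH2Cl2 under air at rt; this divalent-copper-mediated C–O bond formation also retains the alkene geometry and comes back to the route at 21.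

Step 10 (carbomagnesiation). The ortho-MOM-oxy aryl Grignard reagent is hindered and may add slowly or with poor regiocontrol. The fallback is a carbonyl olefination and sets out from 14 as its Grignard reagent 16. Acylation of 16 with N-methoxy-N-methyl-2-{[tri(propan-2-yl)silyl]oxy}acetamide (THF, 0 °C) gives the α-silyloxy ketone F2. Wittig reaction of F2 with Ph3P=CHI (from (iodomethyl)triphenylphosphonium iodide and NaN(SiMe3)2, THF/HMPA, −78 °C) gives the silyl-protected (Z)-vinyl iodide F3. By analogy with Still's Z-selective Wittig reactions of α-alkoxy ketones the ylide substituent should end up cis to the alkoxymethyl arm, but selectivity with an aryl ketone is not assured; the minor E isomer would be removed by chromatography and the geometry checked by NOE. Bu4NF in THF then removes the silyl group and comes back to the route at 18.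

Step 5 (Vilsmeier formylation). Attack at the electron-rich C3–C4 alkene or acid-induced dimerisation of 7 could compete with C6 formylation. The fallback installs the C6 substituent before the alkene exists and builds the acetyl group by halogen–metal exchange; it sets out from 5. NBS (MeCN, 0 °C to rt) gives 6-bromo-7-methoxy-2,2-dimethylchroman-4-one F4; C6 is expected to be favoured over C8 on steric grounds, and any C8 isomer would be separated. NaBH4 in MeOH gives the bromochromanol F5, and TsOH (cat.) in toluene at 80 °C gives 6-bromo-7-methoxy-2,2-dimethyl-2H-chromene F6. Treatment with n-BuLi (THF, −78 °C) and then N-methoxy-N-methylacetamide comes back to the route at 11, bypassing steps 3–7.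

**Further compounds**
F1 | step 13 | 4,4,5,5-tetramethyl-2-[(Z)-2-(4-methyl-2-{[tri(propan-2-yl)silyl]oxy}phenyl)-3-{[tri(propan-2-yl)silyl]oxy}prop-1-en-1-yl]-1,3,2-dioxaborolane | CC1(C)OB(OC1(C)C)/C=C(\CO[Si](C(C)C)(C(C)C)C(C)C)c1ccc(C)cc1O[Si](C(C)C)(C(C)C)C(C)C
F2 | step 10 | 1-[2-(methoxymethoxy)-4-methylphenyl]-2-{[tri(propan-2-yl)silyl]oxy}ethan-1-one | COCOc1cc(C)ccc1C(=O)CO[Si](C(C)C)(C(C)C)C(C)C
F3 | step 10 | {[(Z)-3-iodo-2-[2-(methoxymethoxy)-4-methylphenyl]prop-2-en-1-yl]oxy}tri(propan-2-yl)silane | I/C=C(\CO[Si](C(C)C)(C(C)C)C(C)C)c1ccc(C)cc1OCOC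
F4 | step 5 | 6-bromo-7-methoxy-2,2-dimethylchroman-4-one | CC1(C)CC(=O)c2cc(Br)c(OC)cc2O1
F5 | step 5 | (±)-6-bromo-7-methoxy-2,2-dimethylchroman-4-ol | CC1(C)CC(O)c2cc(Br)c(OC)cc2O1
F6 | step 5 | 6-bromo-7-methoxy-2,2-dimethyl-2H-chromene | CC1(C)C=Cc2cc(Br)c(OC)cc2O1
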